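**Retrosynthetic overview**
1. Target 12 ⇒ chromene ketone 7 + acetylfilicinic acid 10 + CH2O (methylene bridge made last, at the only free ring carbon of 7).
2. Chromene 7 ⇒ pyrone 3 + prenal 4: in one flask a Knoevenagel/oxa-6π annulation builds the 2H-pyran ring, then lactone opening and a dianion Claisen recyclisation build the benzene ring. This fixes the pyran oxygen next to the acetyl-bearing carbon.
3. Pyrone 3 ⇒ acetylacetone 1 + malonyl dichloride 2.
4. Acetylfilicinic acid 10 ⇒ phloracetophenone 8 by dearomatising C-gem-dimethylation (ring A is not made by cyclisation).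
5. Ring order: sacrificial 2-pyrone (step 1) → pyran and benzene rings together (step 2) → preformed ring A joined through CH2 (step 4).

Assumption: the target SMILES has no stereocentre and no stereogenic double bond, so the compound is achiral and needs no stereocontrol; tautomers are drawn as in the given SMILES.

**Step 1**
Reactants: 1 pentane-2,4-dione (acetylacetone); 2 malonyl dichloride
Product: 3 5-acetyl-4-hydroxy-6-methyl-2H-pyran-2-one
Conditions: 2 (1.0 equiv), CH2Cl2, 0 → 40 °C, N2 sweep (−HCl); extract into aq. NaHCO3, re-acidify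
Reagents that add atoms: none
Why: Malonyl chloride pyrone synthesis from a β-diketone: one acid chloride O-acylates the enol and the other C-acylates the central carbon, closing the 5-acyl-4-hydroxy-2-pyrone; no stereocentre is formed.

**Step 2**
Reactants: 3 5-acetyl-4-hydroxy-6-methyl-2H-pyran-2-one; 4 3-methylbut-2-enal (prenal)
Product: 7 1-(5,7-dihydroxy-2,2-dimethyl-2H-chromen-8-yl)ethan-1-one, via pyranopyranone 5 (not isolated), via ring-opened methyl ester 6 (not isolated)
Conditions: 4 (1.1 equiv), EDDA (10 mol%), 3 Å MS, MeOH, 50 °C; then Mg(OMe)2 (2 equiv), 40 °C; evaporate, THF, LDA (4.5 equiv), −78 → 0 °C; 1 M HCl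
Reagents that add atoms: none
Why: Proposed new method: (i) C-3 of the 4-hydroxy-2-pyrone undergoes amine-catalysed Knoevenagel condensation with prenal and the 1-oxatriene closes by oxa-6π electrocyclisation through O-4 (formal [3+3], well precedented for 4-hydroxy-6-methyl-2-pyrone) to give 5, placing the pyran oxygen next to the acetyl-bearing carbon; (ii) 5 is a cyclic enol ester of a β-diketone, so Mg(OMe)2 methanolysis at the lactone carbonyl releases the Mg-chelated diacetylmethanide 6, in which both acyl groups are acetyl and therefore equivalent; (iii) LDA forms the terminal β-diketone dianion, whose CH2 attacks the cis-disposed ester in a 6-exo Claisen (Dieckmann-type) condensation, and loss of methoxide plus enolisation gives the acylphloroglucinol ring irreversibly; the closest known reactions are the Knoevenagel/oxa-6π annulation of 4-hydroxy-2-pyrones, the biomimetic pyrone → acylphloroglucinol Claisen recyclisation with Mg(OMe)2, and terminal acylation of β-diketone dianions by esters; no stereocentre is formed.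

**Step 3**
Reactants: 8 1-(2,4,6-trihydroxyphenyl)ethan-1-one (phloracetophenone)
Product: 10 2-acetyl-3,5-dihydroxy-4,4-dimethylcyclohexa-2,5-dien-1-one (acetylfilicinic acid), via 3-methylphloracetophenone 9 (not isolated)
Conditions: NaOMe (3.2 equiv), MeI (2.2 equiv), MeOH, 0 → 25 °C; then 1 M HCl
Reagents that add atoms: iodomethane CI
Why: Dearomatising double C-methylation of the phloroglucinol polyanion (the standard entry to acylfilicinic acids): the second methyl enters the already methylated, most electron-rich carbon and the gem-dimethyl group blocks rearomatisation; no stereocentre is formed.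

**Step 4**
Reactants: 7 1-(5,7-dihydroxy-2,2-dimethyl-2H-chromen-8-yl)ethan-1-one; 10 2-acetyl-3,5-dihydroxy-4,4-dimethylcyclohexa-2,5-dien-1-one
Product: 12 2-acetyl-6-[(8-acetyl-5,7-dihydroxy-2,2-dimethyl-2H-chromen-6-yl)methyl]-3,5-dihydroxy-4,4-dimethylcyclohexa-2,5-dien-1-one (target), via methylidene trione 11 (not isolated)
Conditions: 10 (2.0 equiv), 37% aq. CH2O (1.1 equiv), 1% aq. KOH, N2, 0 → 20 °C, 20 min; then 1 M HCl; chromatography
Reagents that add atoms: formaldehyde C=O
Why: Knoevenagel condensation of trione 10 with formaldehyde gives the quinone-methide-like enone 11, which is trapped by C-6 of the phenoxide of 7 (its only free ring carbon) in a Michael/Friedel–Crafts alkylation, the classical formaldehyde methylene bridging of filicinic acids; the homodimer of 10 forms reversibly and is removed; no stereocentre is formed.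

**Compound list**
1 | pentane-2,4-dione (acetylacetone) | CC(=O)CC(C)=O | starting material
2 | malonyl dichloride | O=C(Cl)CC(=O)Cl | starting material
3 | 5-acetyl-4-hydroxy-6-methyl-2H-pyran-2-one | CC(=O)C1=C(C)OC(=O)C=C1O | intermediate
4 | 3-methylbut-2-enal (prenal) | CC(C)=CC=O | starting material
5 | 8-acetyl-2,2,7-trimethyl-2H,5H-pyrano[4,3-b]pyran-5-one | CC(=O)C1=C(C)OC(=O)C2=C1OC(C)(C)C=C2 | intermediate
6 | methyl 6-(2,4-dioxopentan-3-yl)-2,2-dimethyl-2H-pyran-5-carboxylate (present as its enolate) | COC(=O)C1=C(C(C(C)=O)C(C)=O)OC(C)(C)C=C1 | intermediate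
7 | 1-(5,7-dihydroxy-2,2-dimethyl-2H-chromen-8-yl)ethan-1-one | CC(=O)c1c(O)cc(O)c2c1OC(C)(C)C=C2 | intermediate
8 | 1-(2,4,6-trihydroxyphenyl)ethan-1-one (phloracetophenone) | CC(=O)c1c(O)cc(O)cc1O | starting material
9 | 1-(2,4,6-trihydroxy-3-methylphenyl)ethan-1-one | CC(=O)c1c(O)cc(O)c(C)c1O | intermediate
10 | 2-acetyl-3,5-dihydroxy-4,4-dimethylcyclohexa-2,5-dien-1-one (acetylfilicinic acid) | CC(=O)C1=C(O)C(C)(C)C(O)=CC1=O | intermediate
11 | 2-acetyl-3-hydroxy-4,4-dimethyl-6-methylidenecyclohex-2-ene-1,5-dione | CC(=O)C1=C(O)C(C)(C)C(=O)C(=C)C1=O | intermediate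
12 | 2-acetyl-6-[(8-acetyl-5,7-dihydroxy-2,2-dimethyl-2H-chromen-6-yl)methyl]-3,5-dihydroxy-4,4-dimethylcyclohexa-2,5-dien-1-one | CC(=O)C1=C(O)C(C)(C)C(O)=C(Cc2c(O)c3c(c(C(C)=O)c2O)OC(C)(C)C=C3)C1=O | target

**Totals**
Total step count: 4. Longest linear sequence: 3 (steps 1, 2, 4); step 3 is a one-step branch.

**Steps most likely to fail**

Step 2 is the riskiest. Methoxide may open 5 at the vinylogous C-7 instead of at the lactone carbonyl, giving a carboxylate that cannot cyclise. The Claisen closure relies on a singly activated methyl ketone. Warming the product phenoxide could scramble the pyran oxygen by retro-6π/6π, which is why the cyclisation is run at or below 0 °C. The fallback sets out from 8: direct condensation of 8 with 4 (EDDA 10 mol%, xylene, 140 °C) runs the Knoevenagel/oxa-6π annulation on the arene itself. It gives 7 in one step but without regiocontrol, together with 1-(5,7-dihydroxy-2,2-dimethyl-2H-chromen-6-yl)ethan-1-one F1, which is removed by chromatography. The route is rejoined at 7.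

Step 4 can give a statistical mixture of the two homodimers and the mixed dimer. The fallback sets out from 10: Eschenmoser's salt (1.1 equiv, MeCN, 20 °C) converts it into the Mannich base 2-acetyl-6-[(dimethylamino)methyl]-3,5-dihydroxy-4,4-dimethylcyclohexa-2,5-dien-1-one F2, which has no free nucleophilic ring carbon and so cannot homodimerise. Heating it with 7 (1.0 equiv, dioxane, 90 °C) expels the amine, generates 11 in the presence of 7 only, and comes back to the route at 12.

Step 1 can over-react, because 3 may be acylated by a second malonyl chloride, and malonyl chloride itself self-condenses. The fallback sets out from 1: MgCl2/pyridine-mediated C-acylation with methyl 3-chloro-3-oxopropanoate (CH2Cl2, 0 °C) gives methyl 4-acetyl-3,5-dioxohexanoate F3. This is lactonised through its enol (DBU cat., toluene, 110 °C) and comes back to the route at 3.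

**Further compounds**
F1 | step 2 | 1-(5,7-dihydroxy-2,2-dimethyl-2H-chromen-6-yl)ethan-1-one | CC(=O)c1c(O)cc2c(c1O)C=CC(C)(C)O2
F2 | step 4 | 2-acetyl-6-[(dimethylamino)methyl]-3,5-dihydroxy-4,4-dimethylcyclohexa-2,5-dien-1-one | CC(=O)C1=C(O)C(C)(C)C(O)=C(CN(C)C)C1=O
F3 | step 1 | methyl 4-acetyl-3,5-dioxohexanoate | COC(=O)CC(=O)C(C(C)=O)C(C)=O
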